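**Retrosynthetic overview**
- The target comes from a C1-O-TBS ether by fluoride desilylation; the oxirane (the only ring, closed in the penultimate step) comes from hydroxyl-directed threo epoxidation of a (9R)-allylic alcohol.
- The C9 carbinol, with the C7–C8 and C9–C10 bonds, comes from a Pd-induced 1,2-shift of a dienyl group from boron to carbon in a dienyl(vinyl)borate, triggered by an (E)-alkenyl bromide, then C–B oxidation.
- The alkenyl bromide (C1–C7, C20) comes from hydrozirconation/bromination of a 2-alkyne, made by Negishi coupling of a (Z)-2-iodoallylic alcohol, itself from trans-hydrostannation of mono-silylated butynediol.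
- The dienyl boronate (C10–C16) comes from methylalumination/borylation of 6-methylhept-5-en-1-yne, made from homoprenyl bromide and acetylide.
- Ring order: no carbocycle; the oxirane is formed last among the skeletal operations (step 9).

Assumption: positions follow the geranylgeraniol skeleton (C1 = CH2OH carbon, C9 = carbinol, C10/C11 = oxirane, C20 = acetoxymethyl carbon); the MandyPhos antipode written as (Sp,Sp) is the one that gives 9R, and its mirror image is used if a test run shows the opposite sense.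

**Route**

Step 1
Reactants: 1 but-2-yne-1,4-diol
Product: 2 4-[(tert-butyldimethylsilyl)oxy]but-2-yn-1-ol
Conditions: TBSCl (1 equiv), imidazole (1.1 equiv), 1 (3 equiv), DMF, 0 °C → rt
Reagents that add atoms: tert-butyldimethylsilyl chloride CC(C)(C)[Si](C)(C)Cl
Why: Statistical monosilylation of a symmetric diol used in excess gives the mono-ether cleanly and leaves one free propargylic hydroxyl as the directing group for step 2.

Step 2
Reactants: 2 4-[(tert-butyldimethylsilyl)oxy]but-2-yn-1-ol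
Product: 4 (Z)-4-[(tert-butyldimethylsilyl)oxy]-2-iodobut-2-en-1-ol, via vinylstannane 3 (not isolated)
Conditions: [Cp*RuCl]4 (1.25 mol%), Bu3SnH (1.05 equiv), CH2Cl2, rt; then I2 (1.1 equiv), 0 °C
Reagents that add atoms: tributyltin hydride CCCC[SnH](CCCC)CCCC (tin only in 3); iodine II
Why: Hydroxyl-directed ruthenium-catalysed trans-hydrostannation puts tin on the carbon next to the free carbinol and hydrogen anti to it, and iododestannylation goes with retention, so iodine ends up cis to CH2OTBS (Z).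

Step 3
Reactants: 4 (Z)-4-[(tert-butyldimethylsilyl)oxy]-2-iodobut-2-en-1-ol; 5 5-bromopent-2-yne
Product: 7 (E)-4-[(tert-butyldimethylsilyl)oxy]-2-(pent-3-yn-1-yl)but-2-en-1-ol, via alkylzinc bromide 6 (not isolated)
Conditions: 5, Zn dust, LiCl, THF, 50 °C; then 4, Pd(OAc)2 (2 mol%), SPhos (4 mol%), THF, rt, slow addition of 6
Reagents that add atoms: zinc [Zn] (only in 6)
Why: Negishi sp3–sp2 cross-coupling proceeds with retention of alkene geometry and tolerates the free hydroxyl under Pd/SPhos with slow addition, so the new chain (C4) is cis to CH2OTBS (C1).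

Step 4
Reactants: 7 (E)-4-[(tert-butyldimethylsilyl)oxy]-2-(pent-3-yn-1-yl)but-2-en-1-ol
Product: 9 (E)-2-[(E)-4-bromopent-3-en-1-yl]-4-[(tert-butyldimethylsilyl)oxy]but-2-en-1-ol, via alkenylzirconocene 8 (not isolated)
Conditions: Cp2Zr(H)Cl (2.3 equiv), THF, rt → 50 °C; then NBS (1.3 equiv), 0 °C
Reagents that add atoms: Schwartz reagent [H][Zr](Cl)(C1C=CC=C1)C1C=CC=C1 (zirconium only in 8); N-bromosuccinimide O=C1CCC(=O)N1Br
Why: Syn hydrozirconation of the 2-alkyne, equilibrated with excess reagent to the less hindered methyl-bearing carbon (about 9:1 expected), then bromodezirconation with retention gives the (E)-2-bromo-2-alkene; the trisubstituted alkene and silyl ether do not react.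

Step 5
Reactants: 10 5-bromo-2-methylpent-2-ene; 11 lithium acetylide ethylenediamine complex
Product: 12 6-methylhept-5-en-1-yne
Conditions: DMSO, 10 °C → rt
Reagents that add atoms: none
Why: SN2 alkylation of acetylide by a primary homoallylic bromide in DMSO.

Step 6
Reactants: 12 6-methylhept-5-en-1-yne
Product: 14 2-[(E)-2,6-dimethylhepta-1,5-dien-1-yl]-4,4,5,5-tetramethyl-1,3,2-dioxaborolane, via alkenylalane 13 (not isolated)
Conditions: Me3Al (2 equiv), Cp2ZrCl2 (20 mol%), CH2Cl2, 0 °C → rt; then MeOBpin, THF, 0 °C → rt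
Reagents that add atoms: trimethylaluminium C[Al](C)C; 2-methoxy-4,4,5,5-tetramethyl-1,3,2-dioxaborolane COB1OC(C)(C)C(C)(C)O1
Why: Negishi zirconium-catalysed syn methylalumination of the terminal alkyne (methyl to the internal carbon, >98% E) followed by aluminium-to-boron transmetalation with retention; the trisubstituted alkene is inert.

Step 7
Reactants: 14 2-[(E)-2,6-dimethylhepta-1,5-dien-1-yl]-4,4,5,5-tetramethyl-1,3,2-dioxaborolane; 15 vinylmagnesium bromide; 9 (E)-2-[(E)-4-bromopent-3-en-1-yl]-4-[(tert-butyldimethylsilyl)oxy]but-2-en-1-ol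
Product: 19 (2E,6E,9R,10E)-1-[(tert-butyldimethylsilyl)oxy]-3-(hydroxymethyl)-7,11,15-trimethylhexadeca-2,6,10,14-tetraen-9-ol, via boron ate complex 16 (not isolated), via trimethylsilyl ether 17 (not isolated), via allylic boronic ester 18 (not isolated)
Conditions: 14, 15, THF, 0 °C → rt (gives 16); 9, Et2NSiMe3, THF, rt, volatiles removed (gives 17); NaOTf, Pd(OAc)2 (2 mol%), (Sp,Sp)-MandyPhos (2.4 mol%), THF/DMSO, 60 °C (gives 18); then 3 M NaOH, 30% H2O2, 0 °C → rt
Reagents that add atoms: N,N-diethyltrimethylsilylamine CCN(CC)[Si](C)(C)C (silicon only in 17 and 18); hydrogen peroxide OO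
Why: Proposed new method: an enantioselective Pd/MandyPhos conjunctive coupling run with a trisubstituted (β,β-dialkyl) alkenyl group as the migrating ligand on boron and an acyclic, O-functionalised (E)-2-bromo-2-alkene as electrophile — oxidative addition gives an alkenyl–Pd(II) species (bromide taken up by NaOTf) that binds the unhindered vinyl group of 16 on the enantioface fixed by the ligand, the dienyl group then shifts 1,2 from boron to C9 anti to palladium (metal-induced 1,2-metallate rearrangement), C7–C8 reductive elimination keeps the bromide geometry and gives (R)-18, and C–B oxidation with retention (the base also removes the TMS ether) gives 19; the closest known reaction type is the Pd-catalysed conjunctive cross-coupling of vinyl- and bis(alkenyl)boron ate complexes with aryl or alkenyl triflates and halides.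

Step 8
Reactants: 19 (2E,6E,9R,10E)-1-[(tert-butyldimethylsilyl)oxy]-3-(hydroxymethyl)-7,11,15-trimethylhexadeca-2,6,10,14-tetraen-9-ol
Product: 20 [(2E,6E,9R,10E)-1-[(tert-butyldimethylsilyl)oxy]-9-hydroxy-7,11,15-trimethylhexadeca-2,6,10,14-tetraen-3-yl]methyl acetate
Conditions: AcCl (1.05 equiv), 2,4,6-collidine (2 equiv), CH2Cl2, −78 °C
Reagents that add atoms: acetyl chloride CC(=O)Cl
Why: Kinetically selective acylation of the primary allylic hydroxyl over the hindered secondary one at low temperature.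

Step 9
Reactants: 20 [(2E,6E,9R,10E)-1-[(tert-butyldimethylsilyl)oxy]-9-hydroxy-7,11,15-trimethylhexadeca-2,6,10,14-tetraen-3-yl]methyl acetate
Product: 21 [(2E,6E,9R)-1-[(tert-butyldimethylsilyl)oxy]-9-hydroxy-7-methyl-9-[(2S,3S)-3-methyl-3-(4-methylpent-3-en-1-yl)oxiran-2-yl]nona-2,6-dien-3-yl]methyl acetate
Conditions: VO(acac)2 (5 mol%), t-BuOOH (1.2 equiv, decane), CH2Cl2, 0 °C
Reagents that add atoms: tert-butyl hydroperoxide CC(C)(C)OO
Why: Vanadium-catalysed hydroxyl-directed epoxidation acts only on the allylic C10=C11 bond, and A(1,3) strain from the methyl cis to C9 holds the C9–H in the alkene plane so oxygen is delivered syn to the hydroxyl, giving the threo (9R,10S,11S) epoxy alcohol (dr about 6–9:1 expected, minor isomer removed by chromatography).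

Step 10
Reactants: 21 [(2E,6E,9R)-1-[(tert-butyldimethylsilyl)oxy]-9-hydroxy-7-methyl-9-[(2S,3S)-3-methyl-3-(4-methylpent-3-en-1-yl)oxiran-2-yl]nona-2,6-dien-3-yl]methyl acetate
Product: 22 [(2E,6E,9R)-1,9-dihydroxy-7-methyl-9-[(2S,3S)-3-methyl-3-(4-methylpent-3-en-1-yl)oxiran-2-yl]nona-2,6-dien-3-yl]methyl acetate
Conditions: TBAF/AcOH (1:1, 3 equiv), THF, 0 °C → rt
Reagents that add atoms: none
Why: Buffered fluoride cleavage of the primary TBS ether leaves the acetate and epoxy alcohol intact, and the trans relation of C1–OH and the acetoxymethyl group across the alkene prevents acyl migration.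

**Compound list**
1 | but-2-yne-1,4-diol | OCC#CCO | starting material
2 | 4-[(tert-butyldimethylsilyl)oxy]but-2-yn-1-ol | OCC#CCO[Si](C)(C)C(C)(C)C | intermediate
3 | (Z)-4-[(tert-butyldimethylsilyl)oxy]-2-(tributylstannyl)but-2-en-1-ol | OC/C([Sn](CCCC)(CCCC)CCCC)=C/CO[Si](C)(C)C(C)(C)C | intermediate
4 | (Z)-4-[(tert-butyldimethylsilyl)oxy]-2-iodobut-2-en-1-ol | OC/C(I)=C/CO[Si](C)(C)C(C)(C)C | intermediate
5 | 5-bromopent-2-yne | CC#CCCBr | starting material
6 | pent-3-yn-1-ylzinc bromide | CC#CCC[Zn]Br | intermediate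
7 | (E)-4-[(tert-butyldimethylsilyl)oxy]-2-(pent-3-yn-1-yl)but-2-en-1-ol | CC#CCC/C(CO)=C\CO[Si](C)(C)C(C)(C)C | intermediate
8 | (E)-alkenylzirconocene chloride from 7, hydroxyl held as zirconocene chloride alkoxide | C/C(=C\CC/C(CO[Zr](Cl)(C1C=CC=C1)C1C=CC=C1)=C\CO[Si](C)(C)C(C)(C)C)[Zr](Cl)(C1C=CC=C1)C1C=CC=C1 | intermediate
9 | (E)-2-[(E)-4-bromopent-3-en-1-yl]-4-[(tert-butyldimethylsilyl)oxy]but-2-en-1-ol | C/C(Br)=C\CC/C(CO)=C\CO[Si](C)(C)C(C)(C)C | intermediate
10 | 5-bromo-2-methylpent-2-ene | CC(C)=CCCBr | starting material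
11 | lithium acetylide ethylenediamine complex | [Li]C#C.NCCN | starting material
12 | 6-methylhept-5-en-1-yne | CC(C)=CCCC#C | intermediate
13 | [(E)-2,6-dimethylhepta-1,5-dien-1-yl]dimethylalane | CC(C)=CCC/C(C)=C/[Al](C)C | intermediate
14 | 2-[(E)-2,6-dimethylhepta-1,5-dien-1-yl]-4,4,5,5-tetramethyl-1,3,2-dioxaborolane | CC(C)=CCC/C(C)=C/B1OC(C)(C)C(C)(C)O1 | intermediate
15 | vinylmagnesium bromide | C=C[Mg]Br | starting material
16 | bromomagnesium [(E)-2,6-dimethylhepta-1,5-dien-1-yl](ethenyl)(pinacolato)borate | CC(C)=CCC/C(C)=C/[B-]1(C=C)OC(C)(C)C(C)(C)O1.[Mg+]Br | intermediate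
17 | [(E)-2-[(E)-4-bromopent-3-en-1-yl]-4-[(tert-butyldimethylsilyl)oxy]but-2-en-1-yl]oxy-trimethylsilane | C/C(Br)=C\CC/C(CO[Si](C)(C)C)=C\CO[Si](C)(C)C(C)(C)C | intermediate
18 | tert-butyldimethyl{[(2E,6E,9R,10E)-7,11,15-trimethyl-9-(4,4,5,5-tetramethyl-1,3,2-dioxaborolan-2-yl)-3-{[(trimethylsilyl)oxy]methyl}hexadeca-2,6,10,14-tetraen-1-yl]oxy}silane | C[Si](C)(C)OC/C(=C/CO[Si](C)(C)C(C)(C)C)CC/C=C(\C)C[C@@H](B1OC(C)(C)C(C)(C)O1)/C=C(\C)CCC=C(C)C | intermediate
19 | (2E,6E,9R,10E)-1-[(tert-butyldimethylsilyl)oxy]-3-(hydroxymethyl)-7,11,15-trimethylhexadeca-2,6,10,14-tetraen-9-ol | OC/C(=C/CO[Si](C)(C)C(C)(C)C)CC/C=C(\C)C[C@@H](O)/C=C(\C)CCC=C(C)C | intermediate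
20 | [(2E,6E,9R,10E)-1-[(tert-butyldimethylsilyl)oxy]-9-hydroxy-7,11,15-trimethylhexadeca-2,6,10,14-tetraen-3-yl]methyl acetate | CC(=O)OC/C(=C/CO[Si](C)(C)C(C)(C)C)CC/C=C(\C)C[C@@H](O)/C=C(\C)CCC=C(C)C | intermediate
21 | [(2E,6E,9R)-1-[(tert-butyldimethylsilyl)oxy]-9-hydroxy-7-methyl-9-[(2S,3S)-3-methyl-3-(4-methylpent-3-en-1-yl)oxiran-2-yl]nona-2,6-dien-3-yl]methyl acetate | CC(=O)OC/C(=C/CO[Si](C)(C)C(C)(C)C)CC/C=C(\C)C[C@@H](O)[C@@H]1O[C@@]1(C)CCC=C(C)C | intermediate
22 | [(2E,6E,9R)-1,9-dihydroxy-7-methyl-9-[(2S,3S)-3-methyl-3-(4-methylpent-3-en-1-yl)oxiran-2-yl]nona-2,6-dien-3-yl]methyl acetate | CC(=O)OC/C(=C/CO)CC/C=C(\C)C[C@@H](O)[C@@H]1O[C@@]1(C)CCC=C(C)C | target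

**Step count**
Total steps: 10. Longest linear sequence: 8 (steps 1, 2, 3, 4, 7, 8, 9, 10).

**Three steps most likely to fail**

Step 7 (the proposed new conjunctive coupling). The risks are direct Suzuki coupling of the dienyl group with the bromide, low enantioselectivity with this hindered migrating group, and halide inhibition. The ee of 19 is the ee of the target, because step 9 is substrate-controlled. The fallback uses known lithiation–borylation chemistry (still a 1,2-boronate shift) and sets out from 9. Silylation with TESCl/imidazole gives triethylsilyl ether F1. Bromine–lithium exchange (t-BuLi, Et2O, −78 °C) gives alkenyllithium F2, which opens ethylene oxide (BF3·OEt2) to homoallylic alcohol F3. i-Pr2NCOCl/Et3N gives N,N-diisopropylcarbamate F4. s-BuLi/(−)-sparteine (Et2O, −78 °C) gives lithiated carbamate F5 (S at carbon), which is borylated with retention by 14 to boron ate complex F6. Warming with MgBr2·OEt2 makes the dienyl group shift from boron to carbon with inversion, giving allylic boronic ester F7. NaOH/H2O2 gives allylic alcohol F8 (9R), and PPTS/MeOH removes the triethylsilyl group, coming back to the route at 19.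

Step 9 (threo selectivity, and competition from the homoallylic C6=C7 bond). The fallback sets out from 20 and comes back at 21, moving from substrate control to reagent control. Stoichiometric Ti(OiPr)4/L-(+)-diisopropyl tartrate/t-BuOOH (CH2Cl2, 4 Å sieves, −20 °C) is used. The facial preference of this tartrate (the one that gives (2S,3S)-epoxy alcohols from E-allylic alcohols) coincides with the A(1,3)-preferred face of the (9R) alcohol. The reaction is slow for this enantiomer, but both control elements point to 21, and homoallylic alkenes are not touched. No new compound is made.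

Step 4 (regiochemistry of hydrozirconation; the 3-bromo regioisomer is hard to separate). The fallback sets out from 4, bypasses 7 and fixes the bromine position by construction. Stille coupling of 4 with tributyl(vinyl)stannane (Pd2(dba)3, AsPh3, NMP) gives dienol F9. 9-BBN-H (2.2 equiv, THF) hydroborates the terminal vinyl group to alkylborane F10 (not isolated). B-alkyl Suzuki coupling (Pd(dppf)Cl2, AsPh3, Cs2CO3, DMF/THF/H2O, rt) then takes place at the C–I bond only of (E)-2-bromo-1-iodoprop-1-ene F11 (made from propyne and IBr by anti addition). Aqueous work-up comes back to the route at 9.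

Further compounds
F1 | step 7 | [(E)-2-[(E)-4-bromopent-3-en-1-yl]-4-[(tert-butyldimethylsilyl)oxy]but-2-en-1-yl]oxy-triethylsilane | C/C(Br)=C\CC/C(CO[Si](CC)(CC)CC)=C\CO[Si](C)(C)C(C)(C)C
F2 | step 7 | alkenyllithium from F1, lithium in place of bromine | C/C([Li])=C\CC/C(CO[Si](CC)(CC)CC)=C\CO[Si](C)(C)C(C)(C)C
F3 | step 7 | (3E,7E)-9-[(tert-butyldimethylsilyl)oxy]-3-methyl-7-{[(triethylsilyl)oxy]methyl}nona-3,7-dien-1-ol | OCC/C(C)=C/CC/C(CO[Si](CC)(CC)CC)=C\CO[Si](C)(C)C(C)(C)C
F4 | step 7 | (3E,7E)-9-[(tert-butyldimethylsilyl)oxy]-3-methyl-7-{[(triethylsilyl)oxy]methyl}nona-3,7-dien-1-yl N,N-diisopropylcarbamate | CC(C)N(C(C)C)C(=O)OCC/C(C)=C/CC/C(CO[Si](CC)(CC)CC)=C\CO[Si](C)(C)C(C)(C)C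
F5 | step 7 | (S)-1-lithio derivative of carbamate F4 | CC(C)N(C(C)C)C(=O)O[C@@H]([Li])C/C(C)=C/CC/C(CO[Si](CC)(CC)CC)=C\CO[Si](C)(C)C(C)(C)C
F6 | step 7 | lithium boronate complex of F5 and 14 | CC(C)N(C(C)C)C(=O)O[C@@H]([B-]1(/C=C(\C)CCC=C(C)C)OC(C)(C)C(C)(C)O1)C/C(C)=C/CC/C(CO[Si](CC)(CC)CC)=C\CO[Si](C)(C)C(C)(C)C.[Li+]
F7 | step 7 | tert-butyldimethyl{[(2E,6E,9R,10E)-7,11,15-trimethyl-9-(4,4,5,5-tetramethyl-1,3,2-dioxaborolan-2-yl)-3-{[(triethylsilyl)oxy]methyl}hexadeca-2,6,10,14-tetraen-1-yl]oxy}silane | CC[Si](CC)(CC)OC/C(=C/CO[Si](C)(C)C(C)(C)C)CC/C=C(\C)C[C@@H](B1OC(C)(C)C(C)(C)O1)/C=C(\C)CCC=C(C)C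
F8 | step 7 | (2E,6E,9R,10E)-1-[(tert-butyldimethylsilyl)oxy]-7,11,15-trimethyl-3-{[(triethylsilyl)oxy]methyl}hexadeca-2,6,10,14-tetraen-9-ol | CC[Si](CC)(CC)OC/C(=C/CO[Si](C)(C)C(C)(C)C)CC/C=C(\C)C[C@@H](O)/C=C(\C)CCC=C(C)C
F0 | step 9 | none | none
F9 | step 4 | (E)-4-[(tert-butyldimethylsilyl)oxy]-2-ethenylbut-2-en-1-ol | C=C/C(CO)=C\CO[Si](C)(C)C(C)(C)C
F10 | step 4 | bis(9-borabicyclo[3.3.1]nonan-9-yl) adduct of F9 (B-alkyl at C5, O-borinate at the hydroxyl) | C1CC2CCCC(C1)B2CC/C(COB1C2CCCC1CCC2)=C\CO[Si](C)(C)C(C)(C)C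
F11 | step 4 | (E)-2-bromo-1-iodoprop-1-ene | C/C(Br)=C\I
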